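# Proposed total synthesis of CNP0018313.0 by late construction of ring E from an aryloxymalonate

**Numbering used throughout.** Rings are lettered A to E from left to right in the target SMILES. In each ring C1 is the carbon that carries the ether oxygen from the preceding ring. Ar4 stands for the octamethylated A–B–C–D aryl group, 2-{4-[2-(3,5-dimethoxyphenoxy)-3,5-dimethoxyphenoxy]-3,5-dimethoxyphenoxy}-3,5-dimethoxyphenyl.

- 1: 3,5-dimethoxyphenol
- 2: 2-bromo-3,5-dimethoxybenzaldehyde
- 3: A–B aldehyde
- 4: A–B formate (not isolated)
- 5: A–B phenol
- 6: 4-bromo-3,5-dimethoxybenzaldehyde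
- 7: A–B–C aldehyde
- 8: A–B–C formate (not isolated)
- 9: A–B–C phenol
- 10: A–B–C–D aldehyde
- 11: A–B–C–D formate (not isolated)
- 12: A–B–C–D phenol, Ar4–OH
- 13: dimethyl bromomalonate
- 14: dimethyl 2-(Ar4-oxy)malonate
- 15: dimethyl 3-oxopentanedioate
- 16: open-chain monoacylation adduct (not isolated)
- 17: pentamer with ring E as dimethyl 2,4,6-trihydroxyisophthalate
- 18: the corresponding diacid (not isolated)
- 19: pentamer octamethyl ether with free ring E
- 20: CNP0018313.0

## Analysis of the target

Compound 20 (C30H22O15) is a linear phlorethol-type pentamer: five benzene rings joined only by four diaryl ether oxygens, with eleven free phenolic hydroxyls and no carbon–carbon bond between rings. Ring A is a 3,5-dihydroxyphenyl group. Rings B and D are 1,2,3,5-tetraoxygenated and carry their two ether oxygens on the adjacent carbons C1 and C6. Ring C is linked through C1, which lies between two hydroxyls, and through C4. Ring E is a 2,4,6-trihydroxyphenyl ether. There is no stereocentre and the diaryl ether axes rotate freely, so the problem is one of constitution only. The free polyphenol is very electron-rich, is oxidised by air (fastest as a phenoxide) and is attacked by electrophiles at every ring CH, so all hydroxyls should stay masked until the last step. The difficulty lies in telling fifteen similar oxygens apart and in forming ether bonds at carbons flanked by two oxygen substituents (C1 of rings B, C, D and E), where both addition–elimination and metal-catalysed coupling are slowed by crowding and electron donation. The strategy rests on ring E: C1 (bearing the oxygen from ring D) with C2 and C6 maps onto the three carbons of a malonate, and C3, C4 and C5 onto an acetone unit. The D–E oxygen can therefore be attached to an sp3 malonate carbon by simple substitution, and ring E can be built around it by a double Claisen condensation.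

## Retrosynthetic reasoning

**20 from 19.** The last operation is cleavage of the eight O–methyl bonds on rings A to D. Methyl ethers are chosen because they survive copper coupling, peracid, alkoxide and hot hydroxide, and because every ring A–D building block is sold with them in place. Ring E needs no protection, since it is formed as a free triol.

**19 from 17.** The two ring E hydrogens at C3 and C5 are traced back to methoxycarbonyl groups. These are the activating groups that make the acetone unit a usable bis-nucleophile. They should leave easily, because a 2,4,6-trihydroxybenzoic acid is a vinylogous β-keto acid and decarboxylates readily. The forward step has to hydrolyse two hydrogen-bonded esters without air oxidation of the ring.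

**17 from 14 and 15 (key disconnection).** The C2–C3 and C5–C6 bonds of ring E are cut. This returns the malonate 14, which already holds the D–E oxygen on its central carbon, and the symmetric ketodiester 15. Cutting here, and not at the D–E oxygen, avoids coupling a phenol to a 2,4,6-trioxygenated aryl halide. Both partners are symmetric, so only one constitution can form. The forward step must achieve a crossed double acylation of 15 by the two ester groups of 14 and aromatisation.

**14 from 12 and 13.** The O–C(sp3) bond is cut. The forward reaction is alkylation of the ring D phenol of 12 with the secondary, doubly activated bromide 13, and no aryl–oxygen bond has to be made at a crowded ring carbon.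

**12 from 10, and 10 from 9 and 2.** The ring D hydroxyl is traced back to a formyl group by oxygen insertion. The C–D ether is cut so that the unhindered ring C phenol of 9 is the nucleophile and 2 the electrophile. The formyl group of 2 serves twice: it assists copper insertion at the neighbouring bromide and then becomes the phenol needed for the next bond. No protecting-group step is needed.

**9 from 7, and 7 from 5 and 6.** The same pair of operations installs ring C. The B–C ether is cut at ring C C1 and the formyl group of 6, para to the bromide, is the masked C4 hydroxyl. This is the one crowded diaryl ether coupling that the route keeps, because ring C cannot be differentiated by a ring construction in few steps.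

**5 from 3, and 3 from 1 and 2.** Ring B is introduced like ring D, from the unhindered phenol 1 and bromide 2. The chain thus grows from A to D with the growing piece always the phenol, and only five commercial compounds are used (1, 2, 6, 13, 15).

## Alternatives that were turned down

**Alternative 1:** Both aryl–oxygen bonds of ring B are cut, so that ring B becomes a twofold electrophile: (η5-cyclopentadienyl)(η6-1,2-dichloro-3,5-dimethoxybenzene)ruthenium hexafluorophosphate, A2. In the forward key step A2 is substituted in one pot, first at ring B C6 by the phenoxide of 4-[2,4-dimethoxy-6-(2,4,6-trimethoxyphenoxy)phenoxy]-2,6-dimethoxyphenol, A3, and then at C1 by the phenoxide of 1. The product is the ruthenium complex of the undecamethyl ether, A1, which is decomplexed and demethylated.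

- For: the route is convergent. The metal cation makes even a methoxylated chloroarene electrophilic under mild conditions and tolerates a 2,6-disubstituted phenoxide. The two chlorines differ (C6 is meta to both methoxy groups, C1 is ortho and para to them), so the order of substitution is predictable.
- Against: the second substitution takes place at a carbon between two substituents on a ring that by then carries three donors. A stoichiometric precious metal and complexation and decomplexation steps are required. A3 already contains the D–E ether, the hardest bond of the molecule, so the problem is moved into a fragment that itself needs some five or six steps.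
- Comparison: Alternative 1 is stronger in convergence and in the mild formation of the crowded 1,2-diether of ring B, where the chosen route uses a copper coupling at a di-ortho-substituted bromide. The chosen route offers instead a D–E ether made by substitution at sp3 carbon, no stoichiometric ruthenium, and commercial precursors for every ring.

**Alternative 2:** Ring A is cut at C1–C6 and C2–C3 (C1 being its ether-bearing carbon). This leads back to the ynol ether 1-(benzyloxy)-2-(ethynyloxy)-3,5-dimethoxybenzene, A5, and 3-ethoxycyclobut-2-en-1-one, A6. On heating, the vinylketene from A6 adds across the alkyne of A5; the new cyclobutenone reopens and electrocyclises (Danheiser benzannulation) to 3-[2-(benzyloxy)-4,6-dimethoxyphenoxy]-5-ethoxyphenol, A4.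

- For: the regiochemistry is fixed by the polarisation of the ynol ether. The conditions are neutral and metal-free. The aryl–oxygen bond exists before the ring does.
- Against: the ring construction is spent on the least demanding ether of the molecule. Ring A has no ortho substituent, and step 1 of the chosen route makes the A–B ether in one coupling from 1 and 2. A5 is a fragile aryl ynol ether that needs two steps from its phenol, A6 is not a bulk reagent, and A4 needs capping of its free hydroxyl and debenzylation. The B–C, C–D and D–E ethers all remain to be made.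
- Comparison: the idea is the same as in the chosen strategy, but applied at the terminus where coupling is easy. Alternative 2 is stronger in that its ring-forming stages are unimolecular and free of any self-condensation issue, and in that it puts the risk on small, cheap material at the start. The chosen strategy places the ring construction where both ortho positions are oxygenated and ends directly in the full skeleton.

**Alternative 3:** Ring D is cut at C3–C4, leading back to 4-(1-ethoxyethenyl)-4-hydroxy-3-(2,4,6-trimethoxyphenoxy)cyclobut-2-en-1-one, A8. Thermolysis (Moore rearrangement) opens A8 to a dienylketene, which closes to the hydroquinone 2-ethoxy-6-(2,4,6-trimethoxyphenoxy)benzene-1,4-diol, A7.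

- For: ring D is built with its four oxygens in defined positions while the D–E oxygen is already in place. The cascade is unimolecular and runs early on cheap material. The two hydroxyls of A7 differ sterically.
- Against: A8 needs a semisquarate carrying the aryloxy group and a regioselective addition of a lithiated enol ether. A7 is an air-sensitive hydroquinone whose unhindered hydroxyl must be capped before the hindered one is arylated by ring C. Mixed ethyl and methyl ethers result. Three further diaryl ethers (C–D, B–C, A–B) follow, two of them at crowded positions, so the sequence is clearly longer.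
- Comparison: Alternative 3 is stronger in placing the risky ring formation at the start and in having no cross- versus self-condensation problem. The chosen strategy uses bulk three-carbon reagents, needs no organolithium or squarate chemistry, and leaves only ester removal and deprotection after its ring-forming step.

Key step: step 8

## Route

Remark on the chemistry: the target has no stereocentre, and bromoaldehydes 2 and 6 are taken as purchasable. In step 8 the methanol is distilled out at 120 °C, because refluxing methanol alone is not expected to carry the Claisen equilibria.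

Step 1
Reactants: 1 3,5-dimethoxyphenol; 2 2-bromo-3,5-dimethoxybenzaldehyde
Product: 3 2-(3,5-dimethoxyphenoxy)-3,5-dimethoxybenzaldehyde (A–B aldehyde)
Conditions: CuI (10 mol%), picolinic acid (20 mol%), K3PO4, DMSO, 90 °C
Reagents that add atoms: none
Why: Ullmann diaryl ether coupling of an unhindered phenol; the ortho formyl group of 2 assists copper insertion into the C–Br bond, and the ligand system is suited to ortho-substituted aryl halides.

Step 2
Reactants: 3 A–B aldehyde
Product: 5 2-(3,5-dimethoxyphenoxy)-3,5-dimethoxyphenol (A–B phenol), via aryl formate 4 (not isolated)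
Conditions: mCPBA (1.1 equiv), CH2Cl2, 0 °C to rt; Me2S; then K2CO3 (cat.), MeOH, rt
Reagents that add atoms: mCPBA (3-chloroperoxybenzoic acid), OOC(=O)c1cccc(Cl)c1
Why: Baeyer–Villiger oxidation of an aryl aldehyde (Dakin-type overall), in which the ortho aryloxy group promotes aryl over hydride migration; the formate is cleaved by methanolysis, and one equivalent of peracid at low temperature limits oxidation of the electron-rich rings.

Step 3
Reactants: 5 A–B phenol; 6 4-bromo-3,5-dimethoxybenzaldehyde
Product: 7 4-[2-(3,5-dimethoxyphenoxy)-3,5-dimethoxyphenoxy]-3,5-dimethoxybenzaldehyde (A–B–C aldehyde)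
Conditions: CuI (20 mol%), picolinic acid (40 mol%), K3PO4, DMSO, 100 °C
Reagents that add atoms: none
Why: Ullmann diaryl ether coupling at a bromide flanked by two methoxy groups; the para formyl group makes the C–Br bond electron-poor, and picolinic acid-ligated copper is known to join ortho-substituted phenols with di-ortho-substituted aryl halides.

Step 4
Reactants: 7 A–B–C aldehyde
Product: 9 4-[2-(3,5-dimethoxyphenoxy)-3,5-dimethoxyphenoxy]-3,5-dimethoxyphenol (A–B–C phenol), via aryl formate 8 (not isolated)
Conditions: mCPBA (1.1 equiv), CH2Cl2, 0 °C to rt; Me2S; then K2CO3 (cat.), MeOH, rt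
Reagents that add atoms: mCPBA (3-chloroperoxybenzoic acid), OOC(=O)c1cccc(Cl)c1
Why: Baeyer–Villiger oxidation of a 4-aryloxy-3,5-dimethoxybenzaldehyde, the same pattern as 3,4,5-trimethoxybenzaldehyde, where the para oxygen ensures aryl migration; methanolysis frees the phenol.

Step 5
Reactants: 9 A–B–C phenol; 2 2-bromo-3,5-dimethoxybenzaldehyde
Product: 10 2-{4-[2-(3,5-dimethoxyphenoxy)-3,5-dimethoxyphenoxy]-3,5-dimethoxyphenoxy}-3,5-dimethoxybenzaldehyde (A–B–C–D aldehyde, Ar4–CHO)
Conditions: CuI (10 mol%), picolinic acid (20 mol%), K3PO4, DMSO, 90 °C
Reagents that add atoms: none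
Why: Ullmann diaryl ether coupling as in step 1; the ring C hydroxyl of 9 has two ortho hydrogens and is an unhindered, electron-rich nucleophile.

Step 6
Reactants: 10 A–B–C–D aldehyde
Product: 12 2-{4-[2-(3,5-dimethoxyphenoxy)-3,5-dimethoxyphenoxy]-3,5-dimethoxyphenoxy}-3,5-dimethoxyphenol (A–B–C–D phenol, Ar4–OH), via aryl formate 11 (not isolated)
Conditions: mCPBA (1.1 equiv), CH2Cl2, 0 °C to rt; Me2S; then K2CO3 (cat.), MeOH, rt
Reagents that add atoms: mCPBA (3-chloroperoxybenzoic acid), OOC(=O)c1cccc(Cl)c1
Why: Baeyer–Villiger oxidation and formate methanolysis as in step 2, on the same 2-aryloxy-3,5-dimethoxybenzaldehyde pattern.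

Step 7
Reactants: 12 A–B–C–D phenol; 13 dimethyl bromomalonate
Product: 14 dimethyl 2-(Ar4-oxy)propanedioate (aryloxymalonate)
Conditions: K2CO3, acetone, 50 °C
Reagents that add atoms: none
Why: Williamson-type SN2 displacement of bromide from a doubly activated secondary carbon by the phenoxide of 12, a standard route to aryloxymalonates; a small excess of 13 limits a second alkylation of the acidic product.

Step 8
Reactants: 14 aryloxymalonate; 15 dimethyl 3-oxopentanedioate
Product: 17 dimethyl 5-(Ar4-oxy)-2,4,6-trihydroxybenzene-1,3-dicarboxylate, via open-chain monoacylation adduct 16 (not isolated)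
Conditions: 15 (2.5 equiv), NaOMe (2.5 equiv), MeOH, rt; added over 4 h to 14 in toluene–diglyme, 120 °C, MeOH distilled off; then 1 M HCl, 0 °C
Reagents that add atoms: none
Why: Crossed double Claisen condensation of the polyketide type: the sodium enolate of 15 adds through a methylene carbon to one ester carbonyl of 14 and methoxide leaves, giving the open-chain tricarbonyl 16 and the C2–C3 bond of ring E. The second methylene of the former oxopentanedioate, now between a ketone and an ester, is deprotonated and attacks the remaining malonate ester in a Dieckmann closure, 6-exo-trig at the ester carbonyl and allowed for either the ketone or the ester enolate form, which forms C5–C6 and closes ring E. The resulting cyclohexane-1,3,5-trione carries a hydrogen on each sp3 ring carbon and enolises three times to the phloroglucinol, held as a stable aryloxide; this aromatisation pulls the reversible Claisen equilibria forward, and removal of methanol at 120 °C helps. The closest known reaction is the condensation of dialkyl malonates with dialkyl 3-oxopentanedioates to dialkyl 2,4,6-trihydroxyisophthalates. No stereocentre is formed, and because both partners are symmetric only one constitution can result. The selectivity needed is cross- over self-condensation of 15 and C- over O-acylation: 15 is kept as its enolate, whose ketone is no longer electrophilic, and is fed slowly to 14, the only good acyl donor present, while O-acylated products revert under the equilibrating conditions. The aryl ethers and the D–E oxygen, which sits on the malonate carbon, are inert to methoxide.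

Step 9
Reactants: 17 pentamer diester
Product: 19 2-(Ar4-oxy)benzene-1,3,5-triol (octamethyl ether of the target), via dicarboxylic acid 18 (not isolated)
Conditions: KOH, H2O–MeOH (degassed), 70 °C, Ar; then HCl to pH 1, 70 °C
Reagents that add atoms: none
Why: Saponification followed by acid-promoted double decarboxylation; 2,4,6-trihydroxybenzoic acids are vinylogous β-keto acids and lose CO2 on warming in acid, as in the classical route to phloroglucinol from its carboxylic esters.

Step 10
Reactants: 19 pentamer octamethyl ether
Product: 20 CNP0018313.0, 2-{2-[4-(2-(3,5-dihydroxyphenoxy)-3,5-dihydroxyphenoxy)-3,5-dihydroxyphenoxy]-3,5-dihydroxyphenoxy}benzene-1,3,5-triol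
Conditions: BBr3 (20 equiv), CH2Cl2, −78 °C to rt, Ar; then H2O, 0 °C
Reagents that add atoms: none
Why: Lewis-acid cleavage of the eight aryl methyl ethers through bromide attack on the O–methyl carbon of the boron-complexed ether; diaryl ether bonds have no sp3 carbon to attack and are kept, and the product is isolated under argon by reversed-phase or Sephadex LH-20 chromatography.

## Compound list

1 | 3,5-dimethoxyphenol | COc1cc(O)cc(OC)c1 | starting material
2 | 2-bromo-3,5-dimethoxybenzaldehyde | O=Cc1cc(OC)cc(OC)c1Br | starting material
3 | 2-(3,5-dimethoxyphenoxy)-3,5-dimethoxybenzaldehyde | O=Cc1cc(OC)cc(OC)c1Oc1cc(OC)cc(OC)c1 | intermediate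
4 | 2-(3,5-dimethoxyphenoxy)-3,5-dimethoxyphenyl formate | O=COc1cc(OC)cc(OC)c1Oc1cc(OC)cc(OC)c1 | intermediate
5 | 2-(3,5-dimethoxyphenoxy)-3,5-dimethoxyphenol | Oc1cc(OC)cc(OC)c1Oc1cc(OC)cc(OC)c1 | intermediate
6 | 4-bromo-3,5-dimethoxybenzaldehyde | O=Cc1cc(OC)c(Br)c(OC)c1 | starting material
7 | 4-[2-(3,5-dimethoxyphenoxy)-3,5-dimethoxyphenoxy]-3,5-dimethoxybenzaldehyde | O=Cc1cc(OC)c(Oc2cc(OC)cc(OC)c2Oc2cc(OC)cc(OC)c2)c(OC)c1 | intermediate
8 | 4-[2-(3,5-dimethoxyphenoxy)-3,5-dimethoxyphenoxy]-3,5-dimethoxyphenyl formate | O=COc1cc(OC)c(Oc2cc(OC)cc(OC)c2Oc2cc(OC)cc(OC)c2)c(OC)c1 | intermediate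
9 | 4-[2-(3,5-dimethoxyphenoxy)-3,5-dimethoxyphenoxy]-3,5-dimethoxyphenol | Oc1cc(OC)c(Oc2cc(OC)cc(OC)c2Oc2cc(OC)cc(OC)c2)c(OC)c1 | intermediate
10 | 2-{4-[2-(3,5-dimethoxyphenoxy)-3,5-dimethoxyphenoxy]-3,5-dimethoxyphenoxy}-3,5-dimethoxybenzaldehyde | O=Cc1cc(OC)cc(OC)c1Oc1cc(OC)c(Oc2cc(OC)cc(OC)c2Oc2cc(OC)cc(OC)c2)c(OC)c1 | intermediate
11 | 2-{4-[2-(3,5-dimethoxyphenoxy)-3,5-dimethoxyphenoxy]-3,5-dimethoxyphenoxy}-3,5-dimethoxyphenyl formate | O=COc1cc(OC)cc(OC)c1Oc1cc(OC)c(Oc2cc(OC)cc(OC)c2Oc2cc(OC)cc(OC)c2)c(OC)c1 | intermediate
12 | 2-{4-[2-(3,5-dimethoxyphenoxy)-3,5-dimethoxyphenoxy]-3,5-dimethoxyphenoxy}-3,5-dimethoxyphenol | Oc1cc(OC)cc(OC)c1Oc1cc(OC)c(Oc2cc(OC)cc(OC)c2Oc2cc(OC)cc(OC)c2)c(OC)c1 | intermediate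
13 | dimethyl bromomalonate (dimethyl 2-bromopropanedioate) | COC(=O)C(Br)C(=O)OC | starting material
14 | dimethyl 2-(2-{4-[2-(3,5-dimethoxyphenoxy)-3,5-dimethoxyphenoxy]-3,5-dimethoxyphenoxy}-3,5-dimethoxyphenoxy)propanedioate | COC(=O)C(Oc1cc(OC)cc(OC)c1Oc1cc(OC)c(Oc2cc(OC)cc(OC)c2Oc2cc(OC)cc(OC)c2)c(OC)c1)C(=O)OC | intermediate
15 | dimethyl 3-oxopentanedioate | COC(=O)CC(=O)CC(=O)OC | starting material
16 | trimethyl 1-(Ar4-oxy)-2,4-dioxopentane-1,3,5-tricarboxylate (open-chain adduct, epimerising mixture with enol forms) | COC(=O)CC(=O)C(C(=O)OC)C(=O)C(Oc1cc(OC)cc(OC)c1Oc1cc(OC)c(Oc2cc(OC)cc(OC)c2Oc2cc(OC)cc(OC)c2)c(OC)c1)C(=O)OC | intermediate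
17 | dimethyl 5-(2-{4-[2-(3,5-dimethoxyphenoxy)-3,5-dimethoxyphenoxy]-3,5-dimethoxyphenoxy}-3,5-dimethoxyphenoxy)-2,4,6-trihydroxybenzene-1,3-dicarboxylate | COC(=O)c1c(O)c(C(=O)OC)c(O)c(Oc2cc(OC)cc(OC)c2Oc2cc(OC)c(Oc3cc(OC)cc(OC)c3Oc3cc(OC)cc(OC)c3)c(OC)c2)c1O | intermediate
18 | 5-(2-{4-[2-(3,5-dimethoxyphenoxy)-3,5-dimethoxyphenoxy]-3,5-dimethoxyphenoxy}-3,5-dimethoxyphenoxy)-2,4,6-trihydroxybenzene-1,3-dicarboxylic acid | OC(=O)c1c(O)c(C(O)=O)c(O)c(Oc2cc(OC)cc(OC)c2Oc2cc(OC)c(Oc3cc(OC)cc(OC)c3Oc3cc(OC)cc(OC)c3)c(OC)c2)c1O | intermediate
19 | 2-(2-{4-[2-(3,5-dimethoxyphenoxy)-3,5-dimethoxyphenoxy]-3,5-dimethoxyphenoxy}-3,5-dimethoxyphenoxy)benzene-1,3,5-triol | Oc1cc(O)c(Oc2cc(OC)cc(OC)c2Oc2cc(OC)c(Oc3cc(OC)cc(OC)c3Oc3cc(OC)cc(OC)c3)c(OC)c2)c(O)c1 | intermediate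
20 | CNP0018313.0, 2-{2-[4-(2-(3,5-dihydroxyphenoxy)-3,5-dihydroxyphenoxy)-3,5-dihydroxyphenoxy]-3,5-dihydroxyphenoxy}benzene-1,3,5-triol | Oc1cc(O)cc(Oc2c(O)cc(O)cc2Oc2c(O)cc(Oc3c(O)cc(O)cc3Oc3c(O)cc(O)cc3O)cc2O)c1 | target

## Step count and risk

Total step count: 10. Longest linear sequence: 10 steps (1 and 2 to 20); the route is fully linear.

**Step 8 (key step).** The likely failures are three. Proton transfer may turn 14 into its unreactive enolate. Methoxide may remove a methoxycarbonyl group from 14 by retro-Claisen cleavage. Self-condensation of 15 may outrun the cross reaction once free 15 is regenerated by the acidic product. In each case the tetramer would be returned or degraded instead of annulated; the aryloxy substituent makes the malonate both more acidic and more crowded than the parent ester for which this condensation is established. The fallback gives up the ring construction and attaches ring E preformed, with the operations already proven for ring C. It sets out from 12, which is coupled with 6 under the copper conditions of step 3 to 4-(Ar4-oxy)-3,5-dimethoxybenzaldehyde F1. Peracid oxidation as in step 4 gives 4-(Ar4-oxy)-3,5-dimethoxyphenyl formate F2, which is not isolated, and methanolysis gives 4-(Ar4-oxy)-3,5-dimethoxyphenol F3. BBr3 then cleaves all ten methyl ethers, and the route is rejoined at 20.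

**Step 3.** Copper insertion into a C–Br bond between two methoxy groups, followed by C–O bond formation with an ortho-aryloxy phenoxide, may be too slow. Protodebromination of 6 and decomposition of the aldehyde would then dominate. The fallback changes the mechanism from metal catalysis to addition–elimination. It sets out from 5, which is treated with 4-fluoro-3,5-dimethoxybenzaldehyde (O=Cc1cc(OC)c(F)c(OC)c1) and K2CO3 in DMSO at 120 to 140 °C. The para formyl group stabilises the Meisenheimer intermediate and fluoride is a small leaving group. The route is rejoined at 7.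

**Step 2 (the same concern applies to step 6).** Hydride instead of aryl migration in the Criegee intermediate would give the benzoic acid, since the formyl carbon is meta to both methoxy groups and has only the ortho aryloxy donor. Competing peracid attack on the 1,3,5-trioxygenated ring A is the second concern. The fallback replaces the formyl mask by an acetyl group, for which the competition is aryl against methyl and aryl migration is assured. It sets out from 1, which is coupled under the conditions of step 1 with 1-(2-bromo-3,5-dimethoxyphenyl)ethan-1-one (CC(=O)c1cc(OC)cc(OC)c1Br) to 1-[2-(3,5-dimethoxyphenoxy)-3,5-dimethoxyphenyl]ethan-1-one F4. Baeyer–Villiger oxidation (mCPBA, CH2Cl2, catalytic CF3CO2H) gives 2-(3,5-dimethoxyphenoxy)-3,5-dimethoxyphenyl acetate F5, and methanolysis with catalytic K2CO3 rejoins the route at 5.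

**Step 7.** The phenoxide of 12 may attack bromine instead of carbon. This would brominate the activated ring D and return malonate. The product may also be alkylated a second time at its acidic C–H. The fallback forms the same O–C bond by carbene O–H insertion. It sets out from 12, which is treated with dimethyl diazomalonate (COC(=O)C(=[N+]=[N-])C(=O)OC) and catalytic Rh2(OAc)4 in CH2Cl2 or benzene at 40 to 80 °C. The route is rejoined at 14.

**Step 10.** Incomplete cleavage of eight ethers would give partly methylated mixtures, and the free undecaphenol may be lost by oxidation during aqueous work-up and chromatography. The fallback changes the isolation to derivatise, purify and release. It sets out from 19, which is demethylated as before. The crude polyphenol is acetylated at once (Ac2O, pyridine) to the undecaacetate of the target F6, which is stable and can be purified on silica; partly methylated acetates are separated and recycled. Acid-catalysed transesterification (HCl in degassed MeOH, rt) then releases the product, and the route is rejoined at 20.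

## Further compounds

F1 | step 8 | 4-(2-{4-[2-(3,5-dimethoxyphenoxy)-3,5-dimethoxyphenoxy]-3,5-dimethoxyphenoxy}-3,5-dimethoxyphenoxy)-3,5-dimethoxybenzaldehyde | O=Cc1cc(OC)c(Oc2cc(OC)cc(OC)c2Oc2cc(OC)c(Oc3cc(OC)cc(OC)c3Oc3cc(OC)cc(OC)c3)c(OC)c2)c(OC)c1
F2 | step 8 | 4-(2-{4-[2-(3,5-dimethoxyphenoxy)-3,5-dimethoxyphenoxy]-3,5-dimethoxyphenoxy}-3,5-dimethoxyphenoxy)-3,5-dimethoxyphenyl formate | O=COc1cc(OC)c(Oc2cc(OC)cc(OC)c2Oc2cc(OC)c(Oc3cc(OC)cc(OC)c3Oc3cc(OC)cc(OC)c3)c(OC)c2)c(OC)c1
F3 | step 8 | 4-(2-{4-[2-(3,5-dimethoxyphenoxy)-3,5-dimethoxyphenoxy]-3,5-dimethoxyphenoxy}-3,5-dimethoxyphenoxy)-3,5-dimethoxyphenol | Oc1cc(OC)c(Oc2cc(OC)cc(OC)c2Oc2cc(OC)c(Oc3cc(OC)cc(OC)c3Oc3cc(OC)cc(OC)c3)c(OC)c2)c(OC)c1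
F0 | step 3 | none | none
F4 | step 2 | 1-[2-(3,5-dimethoxyphenoxy)-3,5-dimethoxyphenyl]ethan-1-one | CC(=O)c1cc(OC)cc(OC)c1Oc1cc(OC)cc(OC)c1
F5 | step 2 | 2-(3,5-dimethoxyphenoxy)-3,5-dimethoxyphenyl acetate | CC(=O)Oc1cc(OC)cc(OC)c1Oc1cc(OC)cc(OC)c1
F0 | step 7 | none | none
F6 | step 10 | undecaacetate of CNP0018313.0 | CC(=O)Oc1cc(OC(C)=O)cc(Oc2c(OC(C)=O)cc(OC(C)=O)cc2Oc2c(OC(C)=O)cc(Oc3c(OC(C)=O)cc(OC(C)=O)cc3Oc3c(OC(C)=O)cc(OC(C)=O)cc3OC(C)=O)cc2OC(C)=O)c1
A1 | alternative 1 | (η5-cyclopentadienyl)ruthenium hexafluorophosphate complex of the undecamethyl ether of the target, metal on ring B, written as its ionic components | COc1cc(OC)cc(Oc2c(OC)cc(OC)cc2Oc2c(OC)cc(Oc3c(OC)cc(OC)cc3Oc3c(OC)cc(OC)cc3OC)cc2OC)c1.[cH-]1cccc1.[Ru+2].F[P-](F)(F)(F)(F)F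
A2 | alternative 1 | (η5-cyclopentadienyl)(η6-1,2-dichloro-3,5-dimethoxybenzene)ruthenium hexafluorophosphate, written as its ionic components | COc1cc(OC)c(Cl)c(Cl)c1.[cH-]1cccc1.[Ru+2].F[P-](F)(F)(F)(F)F
A3 | alternative 1 | 4-[2,4-dimethoxy-6-(2,4,6-trimethoxyphenoxy)phenoxy]-2,6-dimethoxyphenol | Oc1c(OC)cc(Oc2c(OC)cc(OC)cc2Oc2c(OC)cc(OC)cc2OC)cc1OC
A4 | alternative 2 | 3-[2-(benzyloxy)-4,6-dimethoxyphenoxy]-5-ethoxyphenol | CCOc1cc(O)cc(Oc2c(OC)cc(OC)cc2OCc2ccccc2)c1
A5 | alternative 2 | 1-(benzyloxy)-2-(ethynyloxy)-3,5-dimethoxybenzene | C#COc1c(OC)cc(OC)cc1OCc1ccccc1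
A6 | alternative 2 | 3-ethoxycyclobut-2-en-1-one | CCOC1=CC(=O)C1
A7 | alternative 3 | 2-ethoxy-6-(2,4,6-trimethoxyphenoxy)benzene-1,4-diol | CCOc1cc(O)cc(Oc2c(OC)cc(OC)cc2OC)c1O
A8 | alternative 3 | 4-(1-ethoxyethenyl)-4-hydroxy-3-(2,4,6-trimethoxyphenoxy)cyclobut-2-en-1-one (racemic) | CCOC(=C)C1(O)C(Oc2c(OC)cc(OC)cc2OC)=CC1=O
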